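## Retrosynthetic overview

1. The target is a (2R,3S)-flavan-3-ol whose ring A carbon C8 is joined through a CH2 bridge to ring D, a C-methyl, O-methyl acylphloroglucinol. The last bonds made are the ring D aryl–acyl bond (aryl bromide to aryllithium, then the Weinreb amide of (R)-2-methylbutanoic acid), followed by cleavage of seven benzyl ethers.
2. The feature on which the plan rests: ring A is a pentasubstituted phloroglucinol ring in which C8, and not the equally nucleophilic C6, carries the bridge. Ring A is therefore not substituted but built around the C4a=C8a enol ether of a finished ring C, so that C5, C6, C7 and C8 come from an acyl carbon, two alkyne carbons and a diazo carbon that already bears the ring D arm.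
3. Key disconnection: photochemical Wolff rearrangement of a dihydropyranyl diazo ketone (bond C8–C8a) and benzannulation of the vinylketene with triisopropylsiloxyacetylene (bonds C5–C6, C7–C8, C4a–C5).
4. The diazo ketone comes from a 6-acyl dihydropyran, made from the enol triflate of the ring C lactone and a ring D propanal (chromium/nickel coupling, oxidation, diazo transfer). The lactone comes from a glycolate allylation (C3), an aryl ketone, a chelation-controlled reduction (C2), hydroboration and oxidative lactonisation.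
5. Ring order: rings B and D are bought as arenes (ring D is dressed from 2,4,6-trimethoxytoluene), ring C is closed in step 16, ring A in step 21.

Key step: step 21

Remark on the chemistry: carbon C6 of the dihydropyran is not metalated by deprotonation, because an alkyllithium base would also attack the benzylic, oxygen-bearing C2–H and the O-benzyl CH2 groups; the acyl carbon is attached through the lactone enol triflate under neutral chromium/nickel conditions, which also spare the ring D bromide. Triisopropylsiloxyacetylene is assumed not to be a stock reagent and is made in step 9.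

In the step names, ArB stands for 3,4-bis(benzyloxy)phenyl and ArD for 2,6-bis(benzyloxy)-3-bromo-4-methoxy-5-methylphenyl; full names are in the compound list.

## Route

**Step 1**
Reactants: 1 2,4,6-trimethoxytoluene
Product: 3 2,4,6-trimethoxy-3-methylbenzaldehyde, via iminium chloride 2 (not isolated)
Conditions: POCl3, DMF, 0 to 60 °C; then aq. NaOAc
Reagents that add atoms: N,N-dimethylformamide CN(C)C=O; water O
Why: Vilsmeier–Haack formylation of the electron-rich arene should take one of its two equivalent free ring positions, and hydrolysis of the iminium salt releases the aldehyde.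

**Step 2**
Reactants: 3 2,4,6-trimethoxy-3-methylbenzaldehyde
Product: 4 2,6-dihydroxy-4-methoxy-3-methylbenzaldehyde
Conditions: AlCl3 (5 equiv), CH2Cl2, 0 °C to reflux; then 1 M HCl
Reagents that add atoms: none
Why: Chelation-directed Lewis acid ether cleavage should remove only the two methyl groups ortho to the formyl group, since each ortho oxygen can hold aluminium together with the carbonyl oxygen, while the para methoxy group, a vinylogous ester oxygen, cannot.

**Step 3**
Reactants: 4 2,6-dihydroxy-4-methoxy-3-methylbenzaldehyde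
Product: 5 3-bromo-2,6-dihydroxy-4-methoxy-5-methylbenzaldehyde
Conditions: NBS, MeCN, 0 °C
Reagents that add atoms: N-bromosuccinimide O=C1CCC(=O)N1Br
Why: Electrophilic aromatic bromination can only take the single free ring position, which is activated by three oxygen substituents; this bromine marks the later acyl site.

**Step 4**
Reactants: 5 3-bromo-2,6-dihydroxy-4-methoxy-5-methylbenzaldehyde
Product: 6 2,6-bis(benzyloxy)-3-bromo-4-methoxy-5-methylbenzaldehyde
Conditions: BnBr, K2CO3, DMF, 60 °C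
Reagents that add atoms: benzyl bromide BrCc1ccccc1
Why: Williamson ether synthesis on both phenols; warming is expected to overcome the hydrogen bond to the formyl group.

**Step 5**
Reactants: 6 2,6-bis(benzyloxy)-3-bromo-4-methoxy-5-methylbenzaldehyde
Product: 7 ethyl (E)-3-(ArD)prop-2-enoate
Conditions: (EtO)2P(O)CH2CO2Et, NaH, THF, 0 to 50 °C
Reagents that add atoms: triethyl phosphonoacetate CCOC(=O)CP(=O)(OCC)OCC
Why: Horner–Wadsworth–Emmons olefination adds the two missing carbons of the arm and should give the (E)-acrylate.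

**Step 6**
Reactants: 7 ethyl (E)-3-(ArD)prop-2-enoate
Product: 8 ethyl 3-(ArD)propanoate
Conditions: H2 (4 bar), RhCl(PPh3)3 (5 mol%), benzene–EtOH, 40 °C
Reagents that add atoms: none
Why: Homogeneous hydrogenation with RhCl(PPh3)3 saturates the disubstituted alkene without hydrogenolysis of benzyl ethers or of the aryl bromide.

**Step 7**
Reactants: 8 ethyl 3-(ArD)propanoate
Product: 9 3-(ArD)propanal
Conditions: i-Bu2AlH (1.05 equiv), CH2Cl2, −78 °C; then MeOH, aq. potassium sodium tartrate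
Reagents that add atoms: none
Why: Partial ester reduction with i-Bu2AlH at low temperature stops at the aluminium hemiacetal, which gives the aldehyde on work-up.

**Step 8**
Reactants: 10 (R)-2-methylbutanoic acid
Product: 12 (R)-N-methoxy-N,2-dimethylbutanamide, via acylimidazole 11 (not isolated)
Conditions: 1,1'-carbonyldiimidazole, CH2Cl2, 20 °C; then MeNH(OMe)·HCl
Reagents that add atoms: N,O-dimethylhydroxylamine hydrochloride CNOC.Cl
Why: Amide coupling through the acylimidazole proceeds without added strong base, so the alpha stereocentre of the acid is not at risk.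

**Step 9**
Reactants: 13 ethyl formate
Product: 15 triisopropylsiloxyacetylene, via lithium ethynolate 14 (not isolated)
Conditions: CH2Br2, lithium 2,2,6,6-tetramethylpiperidide, THF, −78 °C; 13; n-BuLi, −78 to 20 °C; i-Pr3SiCl, −78 to 0 °C
Reagents that add atoms: dibromomethane BrCBr; triisopropylsilyl chloride CC(C)[Si](Cl)(C(C)C)C(C)C
Why: Kowalski-type ynolate formation (addition of dibromomethyllithium to the ester, bromine–lithium exchange, 1,2-shift) followed by silylation, in which the bulky silyl chloride should go to oxygen and not to carbon.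

**Step 10**
Reactants: 16 (R)-4-benzyloxazolidin-2-one; 17 benzyloxyacetyl chloride
Product: 18 (R)-4-benzyl-3-[(benzyloxy)acetyl]oxazolidin-2-one
Conditions: n-BuLi, THF, −78 °C; then 17, −78 to 0 °C
Reagents that add atoms: none
Why: N-acylation of the lithiated oxazolidinone with the acid chloride.

**Step 11**
Reactants: 18 (R)-4-benzyl-3-[(benzyloxy)acetyl]oxazolidin-2-one
Product: 19 (R)-4-benzyl-3-[(S)-2-(benzyloxy)pent-4-enoyl]oxazolidin-2-one
Conditions: NaN(SiMe3)2, THF, −78 °C; allyl iodide, −78 to −45 °C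
Reagents that add atoms: allyl iodide C=CCI
Why: Evans alkylation: the chelated sodium (Z)-enolate of 18 is shielded on one face by the benzyl group of the (R)-auxiliary, so allyl iodide should add to the other face and set the (S) centre that becomes C3.

**Step 12**
Reactants: 19 (R)-4-benzyl-3-[(S)-2-(benzyloxy)pent-4-enoyl]oxazolidin-2-one
Product: 20 (S)-2-(benzyloxy)-N-methoxy-N-methylpent-4-enamide
Conditions: MeNH(OMe)·HCl, AlMe3, CH2Cl2, −15 to 0 °C
Reagents that add atoms: N,O-dimethylhydroxylamine hydrochloride CNOC.Cl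
Why: Aluminium amide aminolysis (Weinreb transamidation) of the exocyclic imide carbonyl releases the auxiliary without touching the alpha stereocentre.

**Step 13**
Reactants: 21 1,2-bis(benzyloxy)-4-bromobenzene; 20 (S)-2-(benzyloxy)-N-methoxy-N-methylpent-4-enamide
Product: 23 (S)-2-(benzyloxy)-1-(ArB)pent-4-en-1-one, via aryllithium 22 (not isolated)
Conditions: 21, n-BuLi, THF, −78 °C; then 20, −78 to −40 °C; cold 0.5 M HCl
Reagents that add atoms: none
Why: Aryllithium addition to a Weinreb amide stops at the ketone because of the chelated tetrahedral adduct, which also keeps the alpha centre from enolising until work-up.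

**Step 14**
Reactants: 23 (S)-2-(benzyloxy)-1-(ArB)pent-4-en-1-one
Product: 24 (1R,2S)-2-(benzyloxy)-1-(ArB)pent-4-en-1-ol
Conditions: Zn(BH4)2, Et2O, −20 to 0 °C
Reagents that add atoms: none
Why: Chelation-controlled hydride reduction: zinc binds the carbonyl oxygen and the alpha benzyloxy oxygen, hydride arrives on the face next to the small alpha hydrogen, and the anti alcohol with (R) configuration at the future C2 should predominate.

**Step 15**
Reactants: 24 (1R,2S)-2-(benzyloxy)-1-(ArB)pent-4-en-1-ol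
Product: 26 (1R,2S)-2-(benzyloxy)-1-(ArB)pentane-1,5-diol, via alkylborane 25 (not isolated)
Conditions: 9-borabicyclo[3.3.1]nonane (2.5 equiv), THF, 0 to 20 °C; then NaOH, H2O2, 0 °C
Reagents that add atoms: hydrogen peroxide OO
Why: Hydroboration–oxidation: anti-Markovnikov addition of the hindered borane to the terminal alkene and oxidation of the C–B bond give the primary alcohol.

**Step 16**
Reactants: 26 (1R,2S)-2-(benzyloxy)-1-(ArB)pentane-1,5-diol
Product: 28 (5S,6R)-5-(benzyloxy)-6-(ArB)oxan-2-one, via lactol 27 (not isolated)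
Conditions: TEMPO (0.2 equiv), PhI(OAc)2 (2.5 equiv), CH2Cl2, 20 °C
Reagents that add atoms: none
Why: Oxoammonium-mediated oxidative lactonisation: the primary alcohol is oxidised first, the aldehyde closes with the benzylic hydroxyl group to the six-membered lactol, and this is oxidised on to the lactone, which closes ring C with both stereocentres already in place.

**Step 17**
Reactants: 28 (5S,6R)-5-(benzyloxy)-6-(ArB)oxan-2-one
Product: 29 (2R,3S)-3-(benzyloxy)-2-(ArB)-3,4-dihydro-2H-pyran-6-yl trifluoromethanesulfonate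
Conditions: KN(SiMe3)2 added to 28 and PhNTf2, THF–DMPU, −78 °C; filtration through basic alumina, used at once
Reagents that add atoms: N-phenylbis(trifluoromethanesulfonimide) O=S(=O)(N(c1ccccc1)S(=O)(=O)C(F)(F)F)C(F)(F)F
Why: Enol triflate formation: the kinetic potassium enolate of the lactone is sulfonylated on oxygen as it forms, and neither stereocentre is alpha to the carbonyl.

**Step 18**
Reactants: 29 (2R,3S)-3-(benzyloxy)-2-(ArB)-3,4-dihydro-2H-pyran-6-yl trifluoromethanesulfonate; 9 3-(ArD)propanal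
Product: 31 1-[(2R,3S)-3-(benzyloxy)-2-(ArB)-3,4-dihydro-2H-pyran-6-yl]-3-(ArD)propan-1-ol (both carbinol epimers), via alkenylchromium dichloride 30 (not isolated)
Conditions: CrCl2 (5 equiv), NiCl2 (2 mol%), DMF, 20 °C
Reagents that add atoms: none
Why: Nozaki–Hiyama–Kishi coupling: nickel inserts into the alkenyl triflate, transmetalation to chromium gives an alkenylchromium species that adds only to the aldehyde, under neutral conditions that should leave the hindered, electron-rich aryl bromide, the benzyl ethers and the benzylic C2–H alone.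

**Step 19**
Reactants: 31 1-[(2R,3S)-3-(benzyloxy)-2-(ArB)-3,4-dihydro-2H-pyran-6-yl]-3-(ArD)propan-1-ol
Product: 32 1-[(2R,3S)-3-(benzyloxy)-2-(ArB)-3,4-dihydro-2H-pyran-6-yl]-3-(ArD)propan-1-one
Conditions: Dess–Martin periodinane, NaHCO3, CH2Cl2, 0 to 20 °C
Reagents that add atoms: none
Why: Buffered hypervalent iodine oxidation of the allylic alcohol gives the 6-acyl dihydropyran without acid that could hydrolyse the enol ether.

**Step 20**
Reactants: 32 1-[(2R,3S)-3-(benzyloxy)-2-(ArB)-3,4-dihydro-2H-pyran-6-yl]-3-(ArD)propan-1-one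
Product: 34 2-diazo-1-[(2R,3S)-3-(benzyloxy)-2-(ArB)-3,4-dihydro-2H-pyran-6-yl]-3-(ArD)propan-1-one, via trifluoroacetyl ketone 33 (not isolated)
Conditions: LiN(SiMe3)2, THF, −78 °C; CF3CO2CH2CF3; dilute HCl wash; then MsN3, Et3N, H2O, MeCN, 20 °C
Reagents that add atoms: methanesulfonyl azide CS(=O)(=O)N=[N+]=[N-]
Why: Detrifluoroacetylative diazo transfer: the kinetic lithium enolate on the CH2 side of the ketone is trifluoroacetylated, and the activated diketone takes the diazo group from the sulfonyl azide with loss of the trifluoroacetyl group.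

**Step 21**
Reactants: 34 2-diazo-1-[(2R,3S)-3-(benzyloxy)-2-(ArB)-3,4-dihydro-2H-pyran-6-yl]-3-(ArD)propan-1-one; 15 triisopropylsiloxyacetylene
Product: 39 (2R,3S)-3-(benzyloxy)-2-(ArB)-8-[(ArD)methyl]-7-(triisopropylsiloxy)-3,4-dihydro-2H-chromen-5-ol, via vinylketene 35 (not isolated), via vinylcyclobutenone 36 (not isolated), via dienylketene 37 (not isolated), via cyclohexadienone 38 (not isolated)
Conditions: 15 (3 equiv), ClCH2CH2Cl, hν (365 nm LEDs, Pyrex), 20 °C; then 80 °C
Reagents that add atoms: none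
Why: Light of 365 nm is absorbed by the diazo ketone but not by the bromoarene or the benzyl ethers; loss of N2 with Wolff rearrangement moves the dihydropyranyl group to the former diazo carbon (bond C8–C8a) and leaves vinylketene 35, whose ketene alpha carbon already holds the ring D arm. The oxygen-polarised siloxyalkyne adds across the ketene C=C in a (2+2) cycloaddition with its CH terminus on the ketene carbonyl carbon (bonds C5–C6 and C7–C8), and warming opens cyclobutenone 36 in a four-electron electrocyclic step to dienylketene 37. Ring A is then closed by a six-electron electrocyclic reaction between the ketene carbon and C4a of the enol ether (bond C4a–C5), and enolisation of dienone 38 gives the C5 phenol; this is the photochemical, second-generation form of the Danheiser benzannulation, whose closest precedents are diazo ketones of cyclic enones combined with siloxyalkynes. No stereocentre is created, because C4a ends sp2 and C2 and C3 lie away from all bond changes. The step needs the Wolff shift to outrun a 1,2-hydrogen shift from the benzylic CH2, which direct irradiation (loss of N2 concerted with migration from the s-Z conformer) favours over thermal or metal-catalysed decomposition, and it needs one orientation in the cycloaddition, which the polarisation of the alkyne secures. Since C5, C6, C7 and C8 come from the acyl carbon, the two alkyne carbons and the diazo carbon, the bridge can only end at C8.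

**Step 22**
Reactants: 39 (2R,3S)-3-(benzyloxy)-2-(ArB)-8-[(ArD)methyl]-7-(triisopropylsiloxy)-3,4-dihydro-2H-chromen-5-ol
Product: 40 (2R,3S)-3,5,7-tris(benzyloxy)-2-(ArB)-8-[(ArD)methyl]-3,4-dihydro-2H-chromene
Conditions: CsF (4 equiv), BnBr (3 equiv), DMF, 20 °C
Reagents that add atoms: benzyl bromide BrCc1ccccc1
Why: Fluoride cleaves the aryl silyl ether and serves as base for the phenol, and both phenoxides are benzylated in the same flask (Williamson ether synthesis), so that all hydroxyl groups carry one kind of protecting group.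

**Step 23**
Reactants: 40 (2R,3S)-3,5,7-tris(benzyloxy)-2-(ArB)-8-[(ArD)methyl]-3,4-dihydro-2H-chromene; 12 (R)-N-methoxy-N,2-dimethylbutanamide
Product: 42 (2R)-1-[2,4-bis(benzyloxy)-6-methoxy-5-methyl-3-{[(2R,3S)-3,5,7-tris(benzyloxy)-2-(ArB)-3,4-dihydro-2H-chromen-8-yl]methyl}phenyl]-2-methylbutan-1-one, via aryllithium 41 (not isolated)
Conditions: n-BuLi, THF, −78 °C; then 12, −78 to −30 °C; cold 0.5 M HCl
Reagents that add atoms: none
Why: Bromine–lithium exchange at −78 °C is faster than deprotonation of a benzyl ether, and the aryllithium adds to the Weinreb amide to a chelated tetrahedral adduct that releases the ketone only on work-up, so the alpha stereocentre of the acyl group is not exposed to base.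

**Step 24**
Reactants: 42 (2R)-1-[2,4-bis(benzyloxy)-6-methoxy-5-methyl-3-{[(2R,3S)-3,5,7-tris(benzyloxy)-2-(ArB)-3,4-dihydro-2H-chromen-8-yl]methyl}phenyl]-2-methylbutan-1-one
Product: 43 target CNP0299940.2
Conditions: H2 (1 atm), Pd(OH)2 on carbon, THF–MeOH, 20 °C
Reagents that add atoms: none
Why: Hydrogenolysis of the seven benzyl ethers under neutral conditions should leave the hydrogen-bonded aryl ketone, the flavan C2–O1 bond and the three stereocentres unchanged.

## Compound list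

1 | 2,4,6-trimethoxytoluene | Cc1c(OC)cc(OC)cc1OC | starting material
2 | [(2,4,6-trimethoxy-3-methylphenyl)methylidene]dimethylammonium chloride | C[N+](C)=Cc1c(OC)cc(OC)c(C)c1OC.[Cl-] | intermediate (not isolated)
3 | 2,4,6-trimethoxy-3-methylbenzaldehyde | O=Cc1c(OC)cc(OC)c(C)c1OC | intermediate
4 | 2,6-dihydroxy-4-methoxy-3-methylbenzaldehyde | O=Cc1c(O)cc(OC)c(C)c1O | intermediate
5 | 3-bromo-2,6-dihydroxy-4-methoxy-5-methylbenzaldehyde | O=Cc1c(O)c(Br)c(OC)c(C)c1O | intermediate
6 | 2,6-bis(benzyloxy)-3-bromo-4-methoxy-5-methylbenzaldehyde | O=Cc1c(OCc2ccccc2)c(Br)c(OC)c(C)c1OCc1ccccc1 | intermediate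
7 | ethyl (2E)-3-[2,6-bis(benzyloxy)-3-bromo-4-methoxy-5-methylphenyl]prop-2-enoate | CCOC(=O)/C=C/c1c(OCc2ccccc2)c(Br)c(OC)c(C)c1OCc1ccccc1 | intermediate
8 | ethyl 3-[2,6-bis(benzyloxy)-3-bromo-4-methoxy-5-methylphenyl]propanoate | CCOC(=O)CCc1c(OCc2ccccc2)c(Br)c(OC)c(C)c1OCc1ccccc1 | intermediate
9 | 3-[2,6-bis(benzyloxy)-3-bromo-4-methoxy-5-methylphenyl]propanal | O=CCCc1c(OCc2ccccc2)c(Br)c(OC)c(C)c1OCc1ccccc1 | intermediate
10 | (R)-2-methylbutanoic acid | CC[C@@H](C)C(=O)O | starting material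
11 | (2R)-1-(1H-imidazol-1-yl)-2-methylbutan-1-one | CC[C@@H](C)C(=O)n1ccnc1 | intermediate (not isolated)
12 | (2R)-N-methoxy-N,2-dimethylbutanamide | CC[C@@H](C)C(=O)N(C)OC | intermediate
13 | ethyl formate | CCOC=O | starting material
14 | lithium ethynolate | [Li+].[O-]C#C | intermediate (not isolated)
15 | triisopropylsiloxyacetylene, (ethynyloxy)tri(propan-2-yl)silane | C#CO[Si](C(C)C)(C(C)C)C(C)C | intermediate
16 | (4R)-4-benzyl-1,3-oxazolidin-2-one | O=C1OC[C@@H](Cc2ccccc2)N1 | starting material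
17 | (benzyloxy)acetyl chloride | O=C(Cl)COCc1ccccc1 | starting material
18 | (4R)-4-benzyl-3-[(benzyloxy)acetyl]-1,3-oxazolidin-2-one | O=C1OC[C@@H](Cc2ccccc2)N1C(=O)COCc1ccccc1 | intermediate
19 | (4R)-4-benzyl-3-[(2S)-2-(benzyloxy)pent-4-enoyl]-1,3-oxazolidin-2-one | O=C1OC[C@@H](Cc2ccccc2)N1C(=O)[C@H](CC=C)OCc1ccccc1 | intermediate
20 | (2S)-2-(benzyloxy)-N-methoxy-N-methylpent-4-enamide | CON(C)C(=O)[C@H](CC=C)OCc1ccccc1 | intermediate
21 | 1,2-bis(benzyloxy)-4-bromobenzene | Brc1ccc(OCc2ccccc2)c(OCc2ccccc2)c1 | starting material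
22 | [3,4-bis(benzyloxy)phenyl]lithium | [Li]c1ccc(OCc2ccccc2)c(OCc2ccccc2)c1 | intermediate (not isolated)
23 | (2S)-2-(benzyloxy)-1-[3,4-bis(benzyloxy)phenyl]pent-4-en-1-one | C=CC[C@H](OCc1ccccc1)C(=O)c1ccc(OCc2ccccc2)c(OCc2ccccc2)c1 | intermediate
24 | (1R,2S)-2-(benzyloxy)-1-[3,4-bis(benzyloxy)phenyl]pent-4-en-1-ol | C=CC[C@H](OCc1ccccc1)[C@H](O)c1ccc(OCc2ccccc2)c(OCc2ccccc2)c1 | intermediate
25 | 9-[(4S,5R)-4-(benzyloxy)-5-[3,4-bis(benzyloxy)phenyl]-5-(9-borabicyclo[3.3.1]nonan-9-yloxy)pentyl]-9-borabicyclo[3.3.1]nonane | C1CCC2CCCC1B2CCC[C@H](OCc1ccccc1)[C@H](OB1C2CCCC1CCC2)c1ccc(OCc2ccccc2)c(OCc2ccccc2)c1 | intermediate (not isolated)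
26 | (1R,2S)-2-(benzyloxy)-1-[3,4-bis(benzyloxy)phenyl]pentane-1,5-diol | OCCC[C@H](OCc1ccccc1)[C@H](O)c1ccc(OCc2ccccc2)c(OCc2ccccc2)c1 | intermediate
27 | (5S,6R)-5-(benzyloxy)-6-[3,4-bis(benzyloxy)phenyl]oxan-2-ol, both anomers | OC1CC[C@H](OCc2ccccc2)[C@@H](c2ccc(OCc3ccccc3)c(OCc3ccccc3)c2)O1 | intermediate (not isolated)
28 | (5S,6R)-5-(benzyloxy)-6-[3,4-bis(benzyloxy)phenyl]oxan-2-one | O=C1CC[C@H](OCc2ccccc2)[C@@H](c2ccc(OCc3ccccc3)c(OCc3ccccc3)c2)O1 | intermediate
29 | (2R,3S)-3-(benzyloxy)-2-[3,4-bis(benzyloxy)phenyl]-3,4-dihydro-2H-pyran-6-yl trifluoromethanesulfonate | FC(F)(F)S(=O)(=O)OC1=CC[C@H](OCc2ccccc2)[C@@H](c2ccc(OCc3ccccc3)c(OCc3ccccc3)c2)O1 | intermediate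
30 | dichloro[(2R,3S)-3-(benzyloxy)-2-[3,4-bis(benzyloxy)phenyl]-3,4-dihydro-2H-pyran-6-yl]chromium | Cl[Cr](Cl)C1=CC[C@H](OCc2ccccc2)[C@@H](c2ccc(OCc3ccccc3)c(OCc3ccccc3)c2)O1 | intermediate (not isolated)
31 | 1-[(2R,3S)-3-(benzyloxy)-2-[3,4-bis(benzyloxy)phenyl]-3,4-dihydro-2H-pyran-6-yl]-3-[2,6-bis(benzyloxy)-3-bromo-4-methoxy-5-methylphenyl]propan-1-ol, both carbinol epimers | OC(CCc1c(OCc2ccccc2)c(Br)c(OC)c(C)c1OCc1ccccc1)C1=CC[C@H](OCc2ccccc2)[C@@H](c2ccc(OCc3ccccc3)c(OCc3ccccc3)c2)O1 | intermediate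
32 | 1-[(2R,3S)-3-(benzyloxy)-2-[3,4-bis(benzyloxy)phenyl]-3,4-dihydro-2H-pyran-6-yl]-3-[2,6-bis(benzyloxy)-3-bromo-4-methoxy-5-methylphenyl]propan-1-one | O=C(CCc1c(OCc2ccccc2)c(Br)c(OC)c(C)c1OCc1ccccc1)C1=CC[C@H](OCc2ccccc2)[C@@H](c2ccc(OCc3ccccc3)c(OCc3ccccc3)c2)O1 | intermediate
33 | 1-[(2R,3S)-3-(benzyloxy)-2-[3,4-bis(benzyloxy)phenyl]-3,4-dihydro-2H-pyran-6-yl]-2-{[2,6-bis(benzyloxy)-3-bromo-4-methoxy-5-methylphenyl]methyl}-4,4,4-trifluorobutane-1,3-dione | O=C(C(Cc1c(OCc2ccccc2)c(Br)c(OC)c(C)c1OCc1ccccc1)C(=O)C(F)(F)F)C1=CC[C@H](OCc2ccccc2)[C@@H](c2ccc(OCc3ccccc3)c(OCc3ccccc3)c2)O1 | intermediate (not isolated)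
34 | 1-[(2R,3S)-3-(benzyloxy)-2-[3,4-bis(benzyloxy)phenyl]-3,4-dihydro-2H-pyran-6-yl]-3-[2,6-bis(benzyloxy)-3-bromo-4-methoxy-5-methylphenyl]-2-diazopropan-1-one | [N-]=[N+]=C(Cc1c(OCc2ccccc2)c(Br)c(OC)c(C)c1OCc1ccccc1)C(=O)C1=CC[C@H](OCc2ccccc2)[C@@H](c2ccc(OCc3ccccc3)c(OCc3ccccc3)c2)O1 | intermediate
35 | 2-[(2R,3S)-3-(benzyloxy)-2-[3,4-bis(benzyloxy)phenyl]-3,4-dihydro-2H-pyran-6-yl]-3-[2,6-bis(benzyloxy)-3-bromo-4-methoxy-5-methylphenyl]prop-1-en-1-one (vinylketene) | O=C=C(Cc1c(OCc2ccccc2)c(Br)c(OC)c(C)c1OCc1ccccc1)C1=CC[C@H](OCc2ccccc2)[C@@H](c2ccc(OCc3ccccc3)c(OCc3ccccc3)c2)O1 | intermediate (not isolated)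
36 | 4-[(2R,3S)-3-(benzyloxy)-2-[3,4-bis(benzyloxy)phenyl]-3,4-dihydro-2H-pyran-6-yl]-4-{[2,6-bis(benzyloxy)-3-bromo-4-methoxy-5-methylphenyl]methyl}-3-(triisopropylsiloxy)cyclobut-2-en-1-one, both epimers at C4 of the four-membered ring | O=C1C=C(O[Si](C(C)C)(C(C)C)C(C)C)C1(Cc1c(OCc2ccccc2)c(Br)c(OC)c(C)c1OCc1ccccc1)C1=CC[C@H](OCc2ccccc2)[C@@H](c2ccc(OCc3ccccc3)c(OCc3ccccc3)c2)O1 | intermediate (not isolated)
37 | 4-[(2R,3S)-3-(benzyloxy)-2-[3,4-bis(benzyloxy)phenyl]-3,4-dihydro-2H-pyran-6-yl]-5-[2,6-bis(benzyloxy)-3-bromo-4-methoxy-5-methylphenyl]-3-(triisopropylsiloxy)penta-1,3-dien-1-one, ketene arm cis to the dihydropyranyl group | O=C=C/C(O[Si](C(C)C)(C(C)C)C(C)C)=C(/Cc1c(OCc2ccccc2)c(Br)c(OC)c(C)c1OCc1ccccc1)C1=CC[C@H](OCc2ccccc2)[C@@H](c2ccc(OCc3ccccc3)c(OCc3ccccc3)c2)O1 | intermediate (not isolated)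
38 | (2R,3S)-3-(benzyloxy)-2-[3,4-bis(benzyloxy)phenyl]-8-{[2,6-bis(benzyloxy)-3-bromo-4-methoxy-5-methylphenyl]methyl}-7-(triisopropylsiloxy)-2,3,4,4a-tetrahydro-5H-chromen-5-one, both epimers at C4a | O=C1C=C(O[Si](C(C)C)(C(C)C)C(C)C)C(Cc2c(OCc3ccccc3)c(Br)c(OC)c(C)c2OCc2ccccc2)=C2O[C@H](c3ccc(OCc4ccccc4)c(OCc4ccccc4)c3)[C@@H](OCc3ccccc3)CC12 | intermediate (not isolated)
39 | (2R,3S)-3-(benzyloxy)-2-[3,4-bis(benzyloxy)phenyl]-8-{[2,6-bis(benzyloxy)-3-bromo-4-methoxy-5-methylphenyl]methyl}-7-(triisopropylsiloxy)-3,4-dihydro-2H-chromen-5-ol | COc1c(Br)c(OCc2ccccc2)c(Cc2c(O[Si](C(C)C)(C(C)C)C(C)C)cc(O)c3c2O[C@H](c2ccc(OCc4ccccc4)c(OCc4ccccc4)c2)[C@@H](OCc2ccccc2)C3)c(OCc2ccccc2)c1C | intermediate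
40 | (2R,3S)-3,5,7-tris(benzyloxy)-2-[3,4-bis(benzyloxy)phenyl]-8-{[2,6-bis(benzyloxy)-3-bromo-4-methoxy-5-methylphenyl]methyl}-3,4-dihydro-2H-chromene | COc1c(Br)c(OCc2ccccc2)c(Cc2c(OCc3ccccc3)cc(OCc3ccccc3)c3c2O[C@H](c2ccc(OCc4ccccc4)c(OCc4ccccc4)c2)[C@@H](OCc2ccccc2)C3)c(OCc2ccccc2)c1C | intermediate
41 | [2,4-bis(benzyloxy)-6-methoxy-5-methyl-3-{[(2R,3S)-3,5,7-tris(benzyloxy)-2-[3,4-bis(benzyloxy)phenyl]-3,4-dihydro-2H-chromen-8-yl]methyl}phenyl]lithium | COc1c([Li])c(OCc2ccccc2)c(Cc2c(OCc3ccccc3)cc(OCc3ccccc3)c3c2O[C@H](c2ccc(OCc4ccccc4)c(OCc4ccccc4)c2)[C@@H](OCc2ccccc2)C3)c(OCc2ccccc2)c1C | intermediate (not isolated)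
42 | (2R)-1-[2,4-bis(benzyloxy)-6-methoxy-5-methyl-3-{[(2R,3S)-3,5,7-tris(benzyloxy)-2-[3,4-bis(benzyloxy)phenyl]-3,4-dihydro-2H-chromen-8-yl]methyl}phenyl]-2-methylbutan-1-one | CC[C@@H](C)C(=O)c1c(OCc2ccccc2)c(Cc2c(OCc3ccccc3)cc(OCc3ccccc3)c3c2O[C@H](c2ccc(OCc4ccccc4)c(OCc4ccccc4)c2)[C@@H](OCc2ccccc2)C3)c(OCc2ccccc2)c(C)c1OC | intermediate
43 | (2R)-1-[3-{[(2R,3S)-2-(3,4-dihydroxyphenyl)-3,5,7-trihydroxy-3,4-dihydro-2H-chromen-8-yl]methyl}-2,4-dihydroxy-6-methoxy-5-methylphenyl]-2-methylbutan-1-one (CNP0299940.2) | CC[C@@H](C)C(=O)c1c(O)c(Cc2c(O)cc(O)c3c2O[C@H](c2ccc(O)c(O)c2)[C@@H](O)C3)c(O)c(C)c1OC | target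

## Step count and risks

Total step count: 24. Longest linear sequence: 15 steps (steps 10 to 24, from 16 and 17).

The three steps most likely to fail:

**Step 21.** What may go wrong: after loss of N2 part of the material may react through the free carbene, in which a hydrogen of the benzylic CH2 shifts to the carbene carbon faster than the dihydropyranyl group migrates, so that an enone forms in place of the ketene. The ketene that does form may also be consumed by the product phenol. Fallback: ring A would be annulated without the bridge, on a diazo ketone that has no hydrogen next to the diazo carbon, and the bridge would be attached afterwards at C8, the position that 5,7-dialkoxyflavans are known to offer to N-bromosuccinimide. The detour sets out from triflate 29. CrCl2/NiCl2 coupling with acetaldehyde would give 1-[(2R,3S)-3-(benzyloxy)-2-(ArB)-3,4-dihydro-2H-pyran-6-yl]ethan-1-ol F1, and Dess–Martin oxidation the methyl ketone F2. LiN(SiMe3)2 with CF3CO2CH2CF3 would give the trifluoroacetyl ketone F3, and methanesulfonyl azide the terminal diazo ketone F4. Irradiation of F4 with 15 would give the 8-unsubstituted 7-silyloxychroman-5-ol F5, and CsF with benzyl bromide the pentabenzyl ether F6. N-Bromosuccinimide would give the 8-bromide F7, and n-BuLi at −78 °C the 8-lithio compound F8. Addition of F8 to aldehyde 6 would give the diarylcarbinol F9, and Et3SiH with CF3CO2H would reduce F9 to 40, where the route is rejoined.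

**Step 18 (with step 17).** What may go wrong: the ketene acetal triflate may lose triflate by hydrolysis or protonolysis on handling or in DMF before nickel inserts, which returns the lactone. Fallback: the more robust enol phosphate and a tin–lithium exchange would replace the triflate and the chromium reagent. Setting out from lactone 28, KN(SiMe3)2 and (PhO)2P(O)Cl would give the ketene acetal diphenyl phosphate F10. Pd(PPh3)4, Me3SnSnMe3 and LiCl would give the alkenylstannane F11. MeLi at −78 °C would give the 6-lithio dihydropyran F12 by an exchange that needs no deprotonation and is faster than attack on the benzylic positions. F12 would be added at −78 °C to aldehyde 9 to give alcohol 31, where the route is rejoined.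

**Step 23.** What may go wrong: the doubly ortho-substituted aryllithium may add only slowly to the branched amide and instead take a proton from the amide alpha carbon, or on warming from a benzyl ether, which returns debrominated arene and endangers the alpha stereocentre. Fallback: a smaller, more electrophilic partner in two steps. Setting out from amide 12, LiAlH4 at −78 °C would give (R)-2-methylbutanal F13, used at once as a cold solution. Aryllithium 41 would add to it at −78 °C to give the carbinol F14 as a mixture at the carbinol carbon, and buffered Dess–Martin oxidation would give ketone 42, where the route is rejoined.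

## Further compounds

F1 | step 21 | 1-[(2R,3S)-3-(benzyloxy)-2-[3,4-bis(benzyloxy)phenyl]-3,4-dihydro-2H-pyran-6-yl]ethan-1-ol | CC(O)C1=CC[C@H](OCc2ccccc2)[C@@H](c2ccc(OCc3ccccc3)c(OCc3ccccc3)c2)O1
F2 | step 21 | 1-[(2R,3S)-3-(benzyloxy)-2-[3,4-bis(benzyloxy)phenyl]-3,4-dihydro-2H-pyran-6-yl]ethan-1-one | CC(=O)C1=CC[C@H](OCc2ccccc2)[C@@H](c2ccc(OCc3ccccc3)c(OCc3ccccc3)c2)O1
F3 | step 21 | 1-[(2R,3S)-3-(benzyloxy)-2-[3,4-bis(benzyloxy)phenyl]-3,4-dihydro-2H-pyran-6-yl]-4,4,4-trifluorobutane-1,3-dione | O=C(CC(=O)C(F)(F)F)C1=CC[C@H](OCc2ccccc2)[C@@H](c2ccc(OCc3ccccc3)c(OCc3ccccc3)c2)O1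
F4 | step 21 | 1-[(2R,3S)-3-(benzyloxy)-2-[3,4-bis(benzyloxy)phenyl]-3,4-dihydro-2H-pyran-6-yl]-2-diazoethan-1-one | [N-]=[N+]=CC(=O)C1=CC[C@H](OCc2ccccc2)[C@@H](c2ccc(OCc3ccccc3)c(OCc3ccccc3)c2)O1
F5 | step 21 | (2R,3S)-3-(benzyloxy)-2-[3,4-bis(benzyloxy)phenyl]-7-(triisopropylsiloxy)-3,4-dihydro-2H-chromen-5-ol | Oc1cc(O[Si](C(C)C)(C(C)C)C(C)C)cc2O[C@H](c3ccc(OCc4ccccc4)c(OCc4ccccc4)c3)[C@@H](OCc3ccccc3)Cc12
F6 | step 21 | (2R,3S)-3,5,7-tris(benzyloxy)-2-[3,4-bis(benzyloxy)phenyl]-3,4-dihydro-2H-chromene | C(Oc1cc(OCc2ccccc2)cc2O[C@H](c3ccc(OCc4ccccc4)c(OCc4ccccc4)c3)[C@@H](OCc3ccccc3)Cc12)c1ccccc1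
F7 | step 21 | (2R,3S)-3,5,7-tris(benzyloxy)-2-[3,4-bis(benzyloxy)phenyl]-8-bromo-3,4-dihydro-2H-chromene | C(Oc1cc(OCc2ccccc2)c(Br)c2O[C@H](c3ccc(OCc4ccccc4)c(OCc4ccccc4)c3)[C@@H](OCc3ccccc3)Cc12)c1ccccc1
F8 | step 21 | [(2R,3S)-3,5,7-tris(benzyloxy)-2-[3,4-bis(benzyloxy)phenyl]-3,4-dihydro-2H-chromen-8-yl]lithium | C(Oc1cc(OCc2ccccc2)c([Li])c2O[C@H](c3ccc(OCc4ccccc4)c(OCc4ccccc4)c3)[C@@H](OCc3ccccc3)Cc12)c1ccccc1
F9 | step 21 | [2,6-bis(benzyloxy)-3-bromo-4-methoxy-5-methylphenyl][(2R,3S)-3,5,7-tris(benzyloxy)-2-[3,4-bis(benzyloxy)phenyl]-3,4-dihydro-2H-chromen-8-yl]methanol, both carbinol epimers | COc1c(Br)c(OCc2ccccc2)c(C(O)c2c(OCc3ccccc3)cc(OCc3ccccc3)c3c2O[C@H](c2ccc(OCc4ccccc4)c(OCc4ccccc4)c2)[C@@H](OCc2ccccc2)C3)c(OCc2ccccc2)c1C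
F10 | step 18 | (2R,3S)-3-(benzyloxy)-2-[3,4-bis(benzyloxy)phenyl]-3,4-dihydro-2H-pyran-6-yl diphenyl phosphate | O=P(Oc1ccccc1)(Oc1ccccc1)OC1=CC[C@H](OCc2ccccc2)[C@@H](c2ccc(OCc3ccccc3)c(OCc3ccccc3)c2)O1
F11 | step 18 | [(2R,3S)-3-(benzyloxy)-2-[3,4-bis(benzyloxy)phenyl]-3,4-dihydro-2H-pyran-6-yl]trimethylstannane | C[Sn](C)(C)C1=CC[C@H](OCc2ccccc2)[C@@H](c2ccc(OCc3ccccc3)c(OCc3ccccc3)c2)O1
F12 | step 18 | [(2R,3S)-3-(benzyloxy)-2-[3,4-bis(benzyloxy)phenyl]-3,4-dihydro-2H-pyran-6-yl]lithium | [Li]C1=CC[C@H](OCc2ccccc2)[C@@H](c2ccc(OCc3ccccc3)c(OCc3ccccc3)c2)O1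
F13 | step 23 | (R)-2-methylbutanal | CC[C@@H](C)C=O
F14 | step 23 | (2R)-1-[2,4-bis(benzyloxy)-6-methoxy-5-methyl-3-{[(2R,3S)-3,5,7-tris(benzyloxy)-2-[3,4-bis(benzyloxy)phenyl]-3,4-dihydro-2H-chromen-8-yl]methyl}phenyl]-2-methylbutan-1-ol, both carbinol epimers | CC[C@@H](C)C(O)c1c(OCc2ccccc2)c(Cc2c(OCc3ccccc3)cc(OCc3ccccc3)c3c2O[C@H](c2ccc(OCc4ccccc4)c(OCc4ccccc4)c2)[C@@H](OCc2ccccc2)C3)c(OCc2ccccc2)c(C)c1OC
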